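## Retrosynthetic overview

- The target is a mixed bis(2,4-trans-flavan-4-yl) ether. Unit A (5-hydroxy-6,7-dimethoxyflavan, unprimed locants) and unit B (5,6,7-trimethoxyflavan, primed locants) are separated by cutting the ether O–C4' bond and the C4'–C4a' bond together. This gives the 2,4-trans-flavan-4-ol silyl ether of unit A and an (S)-3-aryloxy-3-phenylpropanal, which unite through an oxocarbenium ion that closes ring C' by Friedel–Crafts alkylation.
- Enabling feature: C4' carries the inter-flavan oxygen and is therefore at the aldehyde (acetal) oxidation level. C4a' of ring A' is ortho to O1', ortho to 5'-OMe and para to 7'-OMe, a phloroglucinol-type carbon nucleophile. The open-chain 3,4,5-trimethoxyphenoxy group has two identical ortho carbons, and C2' (phenyl) relays its configuration to C4'.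
- Both halves stem from one chiral ether: Mitsunobu inversion of (R)-1-phenylbut-3-en-1-ol with 3,4,5-trimethoxyphenol, alkene cleavage to the aldehyde (unit B precursor), then oxidation and Friedel–Crafts acylation to (S)-5,6,7-trimethoxyflavanone (ring C of unit A).
- Unit A: chelation-controlled 5-O-demethylation, cis reduction, 5-O-tosylation (a protecting group that also damps ring A), Mitsunobu inversion to the 2,4-trans alcohol, silylation.
- Ring order: ring C of unit A (step 4), then ring C' of unit B (step 11); detosylation ends the route.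

Key step: step 11

Remark on the chemistry: (R)-1-phenylbut-3-en-1-ol of high enantiomeric purity and 3,4,5-trimethoxyphenol are taken as purchasable.

## Route

Step 1
Reactants: 1 (R)-1-phenylbut-3-en-1-ol; 2 3,4,5-trimethoxyphenol
Product: 3 1,2,3-trimethoxy-5-{[(1S)-1-phenylbut-3-en-1-yl]oxy}benzene
Conditions: PPh3, DIAD, toluene, 0 °C → rt
Reagents that add atoms: none
Why: Mitsunobu etherification, in which the phenol displaces the oxyphosphonium of the secondary benzylic alcohol by SN2 with inversion, so the R carbinol should give the S aryl ether that becomes C2 of both flavan units.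

Step 2
Reactants: 3 1,2,3-trimethoxy-5-{[(1S)-1-phenylbut-3-en-1-yl]oxy}benzene
Product: 5 (3S)-3-phenyl-3-(3,4,5-trimethoxyphenoxy)propanal, via diol 4 (not isolated)
Conditions: OsO4 (cat.), NaIO4, 2,6-lutidine, dioxane/H2O, rt
Reagents that add atoms: OsO4, O=[Os](=O)(=O)=O (catalytic oxygen carrier); NaIO4, [Na+].[O-]I(=O)(=O)=O (terminal oxygen source)
Why: Lemieux–Johnson oxidation (dihydroxylation of the terminal alkene to diol 4, then periodate glycol cleavage) under lutidine buffering should give the β-aryloxy aldehyde without touching the electron-rich ring or the stereocentre.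

Step 3
Reactants: 5 (3S)-3-phenyl-3-(3,4,5-trimethoxyphenoxy)propanal
Product: 6 (3S)-3-phenyl-3-(3,4,5-trimethoxyphenoxy)propanoic acid
Conditions: NaClO2, NaH2PO4, 2-methylbut-2-ene (excess), t-BuOH/H2O, 0 °C → rt
Reagents that add atoms: NaClO2, [Na+].[O-]Cl=O
Why: Pinnick oxidation, in which buffered chlorite oxidises the aldehyde chemoselectively and the alkene scavenger removes HOCl before it can chlorinate the trimethoxyphenoxy ring.

Step 4
Reactants: 6 (3S)-3-phenyl-3-(3,4,5-trimethoxyphenoxy)propanoic acid
Product: 8 (2S)-5,6,7-trimethoxy-2-phenylchroman-4-one, via mixed anhydride 7 (not isolated)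
Conditions: (CF3CO)2O, CH2Cl2, 0 °C → rt
Reagents that add atoms: none
Why: Intramolecular Friedel–Crafts acylation through the mixed trifluoroacetic anhydride; the ring carbon ortho to the ether oxygen and to one OMe and para to another is acylated, either ortho position gives the same flavanone, and C2 is not involved.

Step 5
Reactants: 8 (2S)-5,6,7-trimethoxy-2-phenylchroman-4-one
Product: 10 (2S)-5-hydroxy-6,7-dimethoxy-2-phenylchroman-4-one, via dichloroboron chelate 9 (not isolated)
Conditions: BCl3 (1.2 equiv), CH2Cl2, −78 → 0 °C; then H2O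
Reagents that add atoms: none
Why: Chelation-controlled aryl methyl ether cleavage, in which BCl3 bound between the C4 carbonyl and the peri 5-OMe lets chloride remove only that methyl group, and the resulting chelate 9 is hydrolysed on work-up.

Step 6
Reactants: 10 (2S)-5-hydroxy-6,7-dimethoxy-2-phenylchroman-4-one
Product: 11 (2S,4S)-6,7-dimethoxy-2-phenylchroman-4,5-diol
Conditions: NaBH4, THF/MeOH, 0 °C; neutral work-up, used at once
Reagents that add atoms: none
Why: Borohydride reduction of a flavanone, in which axial hydride delivery to the half-chair with pseudoequatorial 2-phenyl should give the 2,4-cis (4S) alcohol under substrate control by C2.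

Step 7
Reactants: 11 (2S,4S)-6,7-dimethoxy-2-phenylchroman-4,5-diol
Product: 12 (2S,4S)-4-hydroxy-6,7-dimethoxy-2-phenylchroman-5-yl 4-methylbenzenesulfonate
Conditions: TsCl, K2CO3, acetone, rt
Reagents that add atoms: 4-methylbenzenesulfonyl chloride, Cc1ccc(cc1)S(Cl)(=O)=O
Why: Chemoselective O-sulfonylation of the phenoxide (K2CO3 does not deprotonate the benzylic alcohol); the tosylate protects the phenol and lowers the donor power of ring A so that ionisation of C4–O is retarded in steps 8 to 11.

Step 8
Reactants: 12 (2S,4S)-4-hydroxy-6,7-dimethoxy-2-phenylchroman-5-yl 4-methylbenzenesulfonate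
Product: 13 (2S,4R)-6,7-dimethoxy-2-phenyl-5-(tosyloxy)chroman-4-yl 4-nitrobenzoate
Conditions: 4-nitrobenzoic acid, PPh3, DIAD, toluene, 0 °C → rt
Reagents that add atoms: 4-nitrobenzoic acid, OC(=O)c1ccc(cc1)[N+](=O)[O-]
Why: Mitsunobu inversion, in which the carboxylate displaces the oxyphosphonium by SN2 on the face opposite the leaving group, turning 4S (cis) into 4R (2,4-trans).

Step 9
Reactants: 13 (2S,4R)-6,7-dimethoxy-2-phenyl-5-(tosyloxy)chroman-4-yl 4-nitrobenzoate
Product: 14 (2S,4R)-4-hydroxy-6,7-dimethoxy-2-phenylchroman-5-yl 4-methylbenzenesulfonate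
Conditions: LiOH, THF/H2O, 0 °C → rt
Reagents that add atoms: none
Why: Saponification of the activated 4-nitrobenzoate by acyl–oxygen cleavage, which leaves C4 untouched, while the aryl tosylate should survive hydroxide at this temperature.

Step 10
Reactants: 14 (2S,4R)-4-hydroxy-6,7-dimethoxy-2-phenylchroman-5-yl 4-methylbenzenesulfonate
Product: 15 (2S,4R)-6,7-dimethoxy-2-phenyl-4-(trimethylsilyloxy)chroman-5-yl 4-methylbenzenesulfonate
Conditions: N-(trimethylsilyl)imidazole, CH2Cl2, rt; filtration through basic alumina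
Reagents that add atoms: N-(trimethylsilyl)imidazole, C[Si](C)(C)n1ccnc1
Why: O-silylation of the hindered secondary alcohol with a neutral, powerful silyl donor, so that no acid or base is present that could ionise or epimerise C4.

Step 11
Reactants: 15 (2S,4R)-6,7-dimethoxy-2-phenyl-4-(trimethylsilyloxy)chroman-5-yl 4-methylbenzenesulfonate; 5 (3S)-3-phenyl-3-(3,4,5-trimethoxyphenoxy)propanal
Product: 18 (2S,4R)-6,7-dimethoxy-2-phenyl-4-{[(2S,4R)-5,6,7-trimethoxy-2-phenylchroman-4-yl]oxy}chroman-5-yl 4-methylbenzenesulfonate, via mixed silyl acetal 16 (not isolated), via oxocarbenium triflate 17 (not isolated)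
Conditions: Me3SiOTf (1.1 equiv), 2,6-di-tert-butyl-4-methylpyridine (1.5 equiv), 4 Å MS, CH2Cl2, −78 °C; then Et3N; chromatography on Et3N-washed SiO2
Reagents that add atoms: none
Why: Proposed new method: Me3SiOTf silylates the aldehyde of 5, the silyl ether oxygen of 15 adds to give mixed silyl acetal 16, loss of hexamethyldisiloxane gives the (E)-oxocarbenium ion 17, and the ortho carbon of the 3,4,5-trimethoxyphenoxy ring attacks the oxocarbenium carbon in an intramolecular Friedel–Crafts alkylation, the arenium ion giving its proton to the hindered pyridine. The closest known reaction types are the silyl-modified Sakurai reaction and reductive etherification (oxocarbenium ion from RCHO, R'OSiMe3 and Me3SiOTf), the acid-mediated closure of 3-aryloxypropanal acetals to 4-alkoxychromans, the oxa-Pictet–Spengler reaction and Friedel–Crafts C-glycosylation; what is new is their combination with a secondary benzylic silyl ether as the alcohol partner. Ring C' closes in the 6-exo-trig mode with respect to the C=O+ bond (6-endo with respect to the arene) through a chair-like transition state. The new stereocentre C4' is controlled by C2': the phenyl group sits pseudoequatorial and allylic-type strain with the peri 5'-OMe forces the bulky oxonium substituent pseudoaxial, which should give the 2',4'-trans (4'R) ether, and reversible ionisation of the product at C4' would return the same isomer by axial recapture. The step needs ionisation at the acetal carbon in the presence of benzylic C–O bonds and has no regiochemical choice on the arene: the electron-withdrawing 5-O-tosyl group retards ionisation at C4 of unit A, the low temperature and the proton scavenger keep TfOH out of the medium, and the two ortho carbons of the phenoxy ring are equivalent. Should aldehyde 5 close first to the silylated flavan-4-ol of unit B, ionisation of that ether and capture of the flavan-4'-yl cation by 15 trans to the 2'-phenyl group would converge on the same product.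

Step 12
Reactants: 18 (2S,4R)-6,7-dimethoxy-2-phenyl-4-{[(2S,4R)-5,6,7-trimethoxy-2-phenylchroman-4-yl]oxy}chroman-5-yl 4-methylbenzenesulfonate
Product: 19 beilschmieflavonoid B
Conditions: KOH, MeOH/THF, 60 °C; then aq. NH4Cl (buffered work-up)
Reagents that add atoms: none
Why: Alkaline S–O cleavage of the aryl tosylate (attack at sulfur, phenoxide as leaving group), to which the bis-benzylic ether and the methyl ethers are inert, with a near-neutral work-up to spare the acid-labile ether.

## Compound list

1 | (R)-1-phenylbut-3-en-1-ol | C=CC[C@@H](O)c1ccccc1 | starting material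
2 | 3,4,5-trimethoxyphenol | COc1cc(O)cc(OC)c1OC | starting material
3 | 1,2,3-trimethoxy-5-{[(1S)-1-phenylbut-3-en-1-yl]oxy}benzene | C=CC[C@H](Oc1cc(OC)c(OC)c(OC)c1)c1ccccc1 | intermediate
4 | (4S)-4-phenyl-4-(3,4,5-trimethoxyphenoxy)butane-1,2-diol (both C2 epimers; not isolated) | OCC(O)C[C@H](Oc1cc(OC)c(OC)c(OC)c1)c1ccccc1 | intermediate
5 | (3S)-3-phenyl-3-(3,4,5-trimethoxyphenoxy)propanal | O=CC[C@H](Oc1cc(OC)c(OC)c(OC)c1)c1ccccc1 | intermediate
6 | (3S)-3-phenyl-3-(3,4,5-trimethoxyphenoxy)propanoic acid | OC(=O)C[C@H](Oc1cc(OC)c(OC)c(OC)c1)c1ccccc1 | intermediate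
7 | (3S)-3-phenyl-3-(3,4,5-trimethoxyphenoxy)propanoic trifluoroacetic anhydride (not isolated) | O=C(OC(=O)C(F)(F)F)C[C@H](Oc1cc(OC)c(OC)c(OC)c1)c1ccccc1 | intermediate
8 | (2S)-5,6,7-trimethoxy-2-phenylchroman-4-one | COc1cc2c(c(OC)c1OC)C(=O)C[C@@H](c1ccccc1)O2 | intermediate
9 | (2S)-5-(dichloroboryloxy)-6,7-dimethoxy-2-phenylchroman-4-one, boron chelated to the C4 carbonyl (not isolated) | COc1cc2c(c(OB(Cl)Cl)c1OC)C(=O)C[C@@H](c1ccccc1)O2 | intermediate
10 | (2S)-5-hydroxy-6,7-dimethoxy-2-phenylchroman-4-one | COc1cc2c(c(O)c1OC)C(=O)C[C@@H](c1ccccc1)O2 | intermediate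
11 | (2S,4S)-6,7-dimethoxy-2-phenylchroman-4,5-diol (2,4-cis) | COc1cc2c(c(O)c1OC)[C@@H](O)C[C@@H](c1ccccc1)O2 | intermediate
12 | (2S,4S)-4-hydroxy-6,7-dimethoxy-2-phenylchroman-5-yl 4-methylbenzenesulfonate | COc1cc2c(c(OS(=O)(=O)c3ccc(C)cc3)c1OC)[C@@H](O)C[C@@H](c1ccccc1)O2 | intermediate
13 | (2S,4R)-6,7-dimethoxy-2-phenyl-5-(tosyloxy)chroman-4-yl 4-nitrobenzoate | COc1cc2c(c(OS(=O)(=O)c3ccc(C)cc3)c1OC)[C@H](OC(=O)c1ccc(cc1)[N+](=O)[O-])C[C@@H](c1ccccc1)O2 | intermediate
14 | (2S,4R)-4-hydroxy-6,7-dimethoxy-2-phenylchroman-5-yl 4-methylbenzenesulfonate (2,4-trans) | COc1cc2c(c(OS(=O)(=O)c3ccc(C)cc3)c1OC)[C@H](O)C[C@@H](c1ccccc1)O2 | intermediate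
15 | (2S,4R)-6,7-dimethoxy-2-phenyl-4-(trimethylsilyloxy)chroman-5-yl 4-methylbenzenesulfonate | COc1cc2c(c(OS(=O)(=O)c3ccc(C)cc3)c1OC)[C@H](O[Si](C)(C)C)C[C@@H](c1ccccc1)O2 | intermediate
16 | (2S,4R)-6,7-dimethoxy-2-phenyl-4-{[(3S)-3-phenyl-3-(3,4,5-trimethoxyphenoxy)-1-(trimethylsilyloxy)propyl]oxy}chroman-5-yl 4-methylbenzenesulfonate (both acetal epimers; not isolated) | COc1cc2c(c(OS(=O)(=O)c3ccc(C)cc3)c1OC)[C@H](OC(O[Si](C)(C)C)C[C@H](Oc1cc(OC)c(OC)c(OC)c1)c1ccccc1)C[C@@H](c1ccccc1)O2 | intermediate
17 | (E)-[(2S,4R)-6,7-dimethoxy-2-phenyl-5-(tosyloxy)chroman-4-yl][(3S)-3-phenyl-3-(3,4,5-trimethoxyphenoxy)propylidene]oxonium triflate (not isolated) | COc1cc2c(c(OS(=O)(=O)c3ccc(C)cc3)c1OC)[C@H](/[O+]=C/C[C@H](Oc1cc(OC)c(OC)c(OC)c1)c1ccccc1)C[C@@H](c1ccccc1)O2.[O-]S(=O)(=O)C(F)(F)F | intermediate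
18 | (2S,4R)-6,7-dimethoxy-2-phenyl-4-{[(2S,4R)-5,6,7-trimethoxy-2-phenylchroman-4-yl]oxy}chroman-5-yl 4-methylbenzenesulfonate | COc1cc2c(c(OS(=O)(=O)c3ccc(C)cc3)c1OC)[C@H](O[C@@H]1C[C@@H](c3ccccc3)Oc3cc(OC)c(OC)c(OC)c31)C[C@@H](c1ccccc1)O2 | intermediate
19 | beilschmieflavonoid B, (2S,4R)-6,7-dimethoxy-2-phenyl-4-{[(2S,4R)-5,6,7-trimethoxy-2-phenylchroman-4-yl]oxy}chroman-5-ol | COc1cc2c(c(O)c1OC)[C@H](O[C@@H]1C[C@@H](c3ccccc3)Oc3cc(OC)c(OC)c(OC)c31)C[C@@H](c1ccccc1)O2 | target

## Step count and risks

Total step count: 12. Longest linear sequence: 12 steps (aldehyde 5 from step 2 is used again in step 11).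

Steps most likely to fail:

**Step 11 (proposed new method).** The silyl-activated aldehyde may close onto its own ring before the silyl ether has added. The benzylic C4'–O bond of the product may ionise, with scrambling to symmetrical ethers or C-arylation at a free C8 position. The oxocarbenium ion may lose the β-aryloxide. The fallback uses known chemistry and pre-assembles the C–O bond before any Lewis acid is present. It sets out from cis-alcohol 12 and acid 6. Mitsunobu esterification (PPh3, DIAD, toluene) should give, with inversion at C4, the ester (2S,4R)-6,7-dimethoxy-2-phenyl-5-(tosyloxy)chroman-4-yl (3S)-3-phenyl-3-(3,4,5-trimethoxyphenoxy)propanoate F1; this also replaces steps 8 to 10. Reductive acetylation of the ester (i-Bu2AlH, CH2Cl2, −78 °C; then Ac2O, pyridine, DMAP) should give the α-acetoxy ether (2S,4R)-4-{[1-acetoxy-(3S)-3-phenyl-3-(3,4,5-trimethoxyphenoxy)propyl]oxy}-6,7-dimethoxy-2-phenylchroman-5-yl 4-methylbenzenesulfonate F2. Ionisation of the acetate with BF3·OEt2 in CH2Cl2 at −78 °C and Friedel–Crafts closure of the same bond comes back to the route at compound 18.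

**Step 8.** The activated benzylic oxyphosphonium may ionise instead of undergoing SN2 displacement, leading to elimination to the flav-3-ene or incomplete inversion, and the peri tosylate may slow the displacement. The fallback replaces SN2 inversion by stereoconvergent SN1 substitution. It sets out from compound 12. Acetolysis (AcOH, cat. camphorsulfonic acid, rt) should let the flavan-4-yl cation be recaptured axially, trans to the 2-phenyl group and away from the peri substituent, giving the acetate (2S,4R)-4-acetoxy-6,7-dimethoxy-2-phenylchroman-5-yl 4-methylbenzenesulfonate F3. Methanolysis (K2CO3, MeOH, 0 °C) comes back to the route at compound 14.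

**Step 4.** Enantiopurity may be lost through acid-mediated opening of the pyranone ring (retro-oxa-Michael) or ionisation of the benzylic C–O bond, and the ring may be trifluoroacetylated instead. The fallback closes the ring at the aldehyde oxidation level and oxidises afterwards. It sets out from compound 5. Intramolecular Friedel–Crafts hydroxyalkylation (Me2AlCl, CH2Cl2, −78 °C) should give (2S)-5,6,7-trimethoxy-2-phenylchroman-4-ol F4 as a mixture at C4, which does not matter. Benzylic oxidation (MnO2, CH2Cl2, rt) comes back to the route at compound 8.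

Further compounds
F1 | step 11 | (2S,4R)-6,7-dimethoxy-2-phenyl-5-(tosyloxy)chroman-4-yl (3S)-3-phenyl-3-(3,4,5-trimethoxyphenoxy)propanoate | COc1cc2c(c(OS(=O)(=O)c3ccc(C)cc3)c1OC)[C@H](OC(=O)C[C@H](Oc1cc(OC)c(OC)c(OC)c1)c1ccccc1)C[C@@H](c1ccccc1)O2
F2 | step 11 | (2S,4R)-4-{[1-acetoxy-(3S)-3-phenyl-3-(3,4,5-trimethoxyphenoxy)propyl]oxy}-6,7-dimethoxy-2-phenylchroman-5-yl 4-methylbenzenesulfonate (both acetal epimers) | COc1cc2c(c(OS(=O)(=O)c3ccc(C)cc3)c1OC)[C@H](OC(OC(C)=O)C[C@H](Oc1cc(OC)c(OC)c(OC)c1)c1ccccc1)C[C@@H](c1ccccc1)O2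
F3 | step 8 | (2S,4R)-4-acetoxy-6,7-dimethoxy-2-phenylchroman-5-yl 4-methylbenzenesulfonate | COc1cc2c(c(OS(=O)(=O)c3ccc(C)cc3)c1OC)[C@H](OC(C)=O)C[C@@H](c1ccccc1)O2
F4 | step 4 | (2S)-5,6,7-trimethoxy-2-phenylchroman-4-ol (both C4 epimers) | COc1cc2c(c(OC)c1OC)C(O)C[C@@H](c1ccccc1)O2
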